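**Plan**

Locants: cyclohexane C1′ (quaternary), C2′ (C=CH2), C3′ (CHCH3), C4′–C6′ (CH2); chromene numbered as usual; linker C1′–CβH2–CαH2–C2(chromene).
Retrosynthetic cuts, in order: the two MOM ethers; C2′=CH2 (back to a C2′ carbinol); chromene C3=C4 and O1–C2 (back to the epoxide of an (E)-alkene and a free phenol); Cα–C2 (B-alkyl Suzuki); Cβ=Cα (back to a C1′ formyl group); finally the ring bonds C5′–C6′ and C1′–C2′ (Diels–Alder).
Enabling feature: C2′ lies between the quaternary C1′ and the methyl-bearing C3′ and can be carried as an allylic silyloxy carbon, so C2′–C3′–C4′–C5′ is a 1-silyloxy-2-methylbutadiene and C6′=C1′(CH3)–CHO is methacrolein, whose formyl carbon becomes Cβ.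
Forward order: cyclohexene ring (step 2), saturation and vinyl group (steps 3–4), arene fragment (steps 5–10), fragment union (step 11), pyran ring (steps 12–14), exocyclic methylene (steps 15–17), deprotection (step 18).
Stereochemistry: C1′ from the chiral oxazaborolidinium catalyst; C3′ relayed from C1′ through the endo-derived C2′–OTBS by face-selective hydrogenation; chromene C2 from reagent-controlled Shi epoxidation followed by invertive 6-endo epoxide opening.

Key step: step 2

Assumption: the (S)-prolinol-derived oxazaborolidinium ion is taken to expose the enal face that leads to the (1S,2R) adduct 4 (formyl C–H···O binding model); if the sense were opposite, the (R)-catalyst would be used with no other change.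

**Route**

Step 1
Reactants: 1 (E)-2-methylbut-2-enal
Product: 2 (E)-tert-butyl(dimethyl)[(2-methylbuta-1,3-dien-1-yl)oxy]silane
Conditions: TBSOTf, Et3N, Et2O, 0 °C to rt
Reagents that add atoms: tert-butyldimethylsilyl trifluoromethanesulfonate, CC(C)(C)[Si](C)(C)OS(=O)(=O)C(F)(F)F
Why: Silyl dienol ether formation (O-silylation and γ-deprotonation of the s-trans enal) should give the (1E)-diene with the silyloxy group on the outside of the s-cis form.

Step 2
Reactants: 2 (E)-tert-butyl(dimethyl)[(2-methylbuta-1,3-dien-1-yl)oxy]silane; 3 2-methylprop-2-enal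
Product: 4 (1S,2R)-2-{[tert-butyl(dimethyl)silyl]oxy}-1,3-dimethylcyclohex-3-ene-1-carbaldehyde
Conditions: (S)-3,3-diphenyl-1-(o-tolyl)tetrahydro-1H,3H-pyrrolo[1,2-c][1,3,2]oxazaborole·HNTf2 (0.2 equiv), 3 (1.5 equiv), CH2Cl2, −78 °C
Reagents that add atoms: none
Why: The boron-bound s-trans methacrolein reacts with the diene through an asynchronous concerted [4+2] transition state in which the unsubstituted diene terminus bonds first to the β-CH2 of the enal (ring bond C5′–C6′) and the silyloxy-bearing terminus then closes onto the α-carbon (C1′–C2′). The closest known reaction type is the oxazaborolidinium-catalysed enantioselective Diels–Alder reaction of 2-substituted acroleins with silyloxy dienes. The cyclohexene is closed in the intermolecular suprafacial [4π+2π] cycloaddition mode, both ring bonds arising in the one operation. The quaternary centre C1′ is controlled by the catalyst, which shields one face of the coordinated enal, and the carbinol centre C2′ is controlled relative to it by the endo approach (formyl under the diene, α-methyl outside), which places OTBS cis to CHO. The step needs the "ortho" regiochemistry, secured by the 1-silyloxy group, whose donation puts the largest HOMO coefficient on the remote CH2 terminus and overrides the weaker opposite bias of the 2-methyl group. It also needs endo and facial selectivity, which rest on secondary overlap of the formyl group and on the rigid C–H···O-organised enal–catalyst complex.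

Step 3
Reactants: 4 (1S,2R)-2-{[tert-butyl(dimethyl)silyl]oxy}-1,3-dimethylcyclohex-3-ene-1-carbaldehyde
Product: 5 (1S,2R,3R)-2-{[tert-butyl(dimethyl)silyl]oxy}-1,3-dimethylcyclohexane-1-carbaldehyde
Conditions: H2 (3 atm), 5% Rh/Al2O3, EtOAc, rt
Reagents that add atoms: none
Why: Heterogeneous catalytic hydrogenation should deliver both hydrogens to the ring face opposite the pseudoaxial allylic OTBS group and the cis formyl group, so that the C3′ methyl ends cis to the formyl carbon; rhodium on alumina is chosen to limit allylic C–O hydrogenolysis and alkene migration.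

Step 4
Reactants: 5 (1S,2R,3R)-2-{[tert-butyl(dimethyl)silyl]oxy}-1,3-dimethylcyclohexane-1-carbaldehyde
Product: 6 tert-butyl{[(1R,2R,6R)-2-ethenyl-2,6-dimethylcyclohexyl]oxy}dimethylsilane
Conditions: Ph3PCH3Br, KN(SiMe3)2, THF, 0 °C to rt
Reagents that add atoms: methyltriphenylphosphonium bromide, C[P+](c1ccccc1)(c1ccccc1)c1ccccc1.[Br-]
Why: Wittig methylenation of the non-enolisable neopentyl aldehyde turns the formyl carbon into Cβ and adds Cα without touching a stereocentre.

Step 5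
Reactants: 7 4-methoxybenzene-1,2-diol
Product: 8 4-methoxy-1,2-bis(methoxymethoxy)benzene
Conditions: MOMCl, i-Pr2NEt, CH2Cl2, 0 °C to rt
Reagents that add atoms: chloromethyl methyl ether, COCCl
Why: O-Alkylation of both catechol hydroxyls (MOM acetal formation) gives ethers that should survive the organolithium, palladium, oxidant and fluoride steps.

Step 6
Reactants: 8 4-methoxy-1,2-bis(methoxymethoxy)benzene
Product: 9 1-bromo-2-methoxy-4,5-bis(methoxymethoxy)benzene
Conditions: NBS, MeCN, 0 °C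
Reagents that add atoms: N-bromosuccinimide, O=C1CCC(=O)N1Br
Why: Electrophilic aromatic bromination should occur at C5, the only position that is para to an acetal oxygen and ortho to OMe without lying between two substituents.

Step 7
Reactants: 9 1-bromo-2-methoxy-4,5-bis(methoxymethoxy)benzene
Product: 12 2-methoxy-4,5-bis(methoxymethoxy)phenol, via aryllithium 10 (not isolated), via arylboronate 11 (not isolated)
Conditions: n-BuLi, THF, −78 °C; B(OMe)3, −78 to 0 °C; then 30% H2O2, aq. NaOH, 0 °C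
Reagents that add atoms: hydrogen peroxide, OO
Why: Bromine–lithium exchange, borylation and oxidative 1,2-migration of the aryl group from boron to oxygen (boronate oxidation) convert the C–Br bond into the phenolic C–O bond at the same carbon.

Step 8
Reactants: 12 2-methoxy-4,5-bis(methoxymethoxy)phenol
Product: 13 2-[2-methoxy-4,5-bis(methoxymethoxy)phenoxy]oxane
Conditions: 3,4-dihydro-2H-pyran, PPTS (cat.), CH2Cl2, rt
Reagents that add atoms: 3,4-dihydro-2H-pyran, C1=COCCC1
Why: Acid-catalysed addition of the phenol to the enol ether (tetrahydropyranylation) masks the future pyran oxygen as an acetal that is cleaved by much weaker acid than the MOM ethers and directs ortho-lithiation.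

Step 9
Reactants: 13 2-[2-methoxy-4,5-bis(methoxymethoxy)phenoxy]oxane; 14 1-bromobut-2-yne
Product: 16 2-[2-(but-2-yn-1-yl)-6-methoxy-3,4-bis(methoxymethoxy)phenoxy]oxane, via aryllithium 15 (not isolated)
Conditions: n-BuLi, TMEDA, THF, −20 to 0 °C; then CuBr·SMe2 (0.1 equiv), 14, −78 °C to rt
Reagents that add atoms: none
Why: Directed ortho-metalation should take place at the ring position flanked by the two lithium-chelating acetal ethers (OTHP and OMOM) in preference to the position next to the weaker OMe director, and SN2 alkylation of the aryl anion with the primary propargylic bromide then installs the butynyl group.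

Step 10
Reactants: 16 2-[2-(but-2-yn-1-yl)-6-methoxy-3,4-bis(methoxymethoxy)phenoxy]oxane
Product: 18 2-{2-[(2E)-3-iodobut-2-en-1-yl]-6-methoxy-3,4-bis(methoxymethoxy)phenoxy}oxane, via alkenylzirconocene 17 (not isolated)
Conditions: Cp2Zr(H)Cl (2.5 equiv), THF, 50 °C; then I2, THF, 0 °C
Reagents that add atoms: iodine, [I][I]
Why: Hydrozirconation (syn addition, zirconium settling on the less hindered methyl-bearing alkyne carbon under equilibrating conditions) followed by iodinolysis with retention should give the (E)-2-iodoalkene.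

Step 11
Reactants: 6 tert-butyl{[(1R,2R,6R)-2-ethenyl-2,6-dimethylcyclohexyl]oxy}dimethylsilane; 18 2-{2-[(2E)-3-iodobut-2-en-1-yl]-6-methoxy-3,4-bis(methoxymethoxy)phenoxy}oxane
Product: 20 2-{2-[(2E)-5-[(1R,2R,3R)-2-{[tert-butyl(dimethyl)silyl]oxy}-1,3-dimethylcyclohexyl]-3-methylpent-2-en-1-yl]-6-methoxy-3,4-bis(methoxymethoxy)phenoxy}oxane, via alkylborane 19 (not isolated)
Conditions: 9-BBN, THF, rt; then 18, Pd(dppf)Cl2 (5 mol %), AsPh3, Cs2CO3, DMF/THF/H2O, rt
Reagents that add atoms: none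
Why: Anti-Markovnikov hydroboration of the only alkene of 6 and B-alkyl Suzuki–Miyaura coupling with retention of the vinyl iodide geometry join the fragments at Cα–C2 and create the (E)-trisubstituted alkene.

Step 12
Reactants: 20 2-{2-[(2E)-5-[(1R,2R,3R)-2-{[tert-butyl(dimethyl)silyl]oxy}-1,3-dimethylcyclohexyl]-3-methylpent-2-en-1-yl]-6-methoxy-3,4-bis(methoxymethoxy)phenoxy}oxane
Product: 21 2-{2-{[(2R,3R)-3-{2-[(1R,2R,3R)-2-{[tert-butyl(dimethyl)silyl]oxy}-1,3-dimethylcyclohexyl]ethyl}-3-methyloxiran-2-yl]methyl}-6-methoxy-3,4-bis(methoxymethoxy)phenoxy}oxane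
Conditions: 1,2:4,5-di-O-isopropylidene-β-D-erythro-hexo-2,3-diulo-2,6-pyranose (0.3 equiv), KHSO5 (as 2KHSO5·KHSO4·K2SO4), K2CO3, Bu4NHSO4, MeCN/CH2(OMe)2/aq. Na2B4O7 buffer, 0 °C
Reagents that add atoms: potassium peroxymonosulfate, [K+].[O-]S(=O)(=O)OO
Why: Shi epoxidation with the D-fructose-derived ketone, which is reliable for (E)-trisubstituted alkenes through the spiro dioxirane transition state, should give the (2R,3R)-epoxide of the only alkene in 20.

Step 13
Reactants: 21 2-{2-{[(2R,3R)-3-{2-[(1R,2R,3R)-2-{[tert-butyl(dimethyl)silyl]oxy}-1,3-dimethylcyclohexyl]ethyl}-3-methyloxiran-2-yl]methyl}-6-methoxy-3,4-bis(methoxymethoxy)phenoxy}oxane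
Product: 23 (2S,3R)-2-{2-[(1R,2R,3R)-2-{[tert-butyl(dimethyl)silyl]oxy}-1,3-dimethylcyclohexyl]ethyl}-8-methoxy-5,6-bis(methoxymethoxy)-2-methyl-3,4-dihydro-2H-chromen-3-ol, via phenol epoxide 22 (not isolated)
Conditions: PPTS (0.2 equiv), MeOH, 0 °C to rt; then CSA (0.1 equiv), CH2Cl2, 0 °C
Reagents that add atoms: none
Why: Mild acid removes the THP acetal selectively, and the freed phenol, the only hydroxyl ortho to the side chain, should open the epoxide in the 6-endo mode at the tertiary carbon with inversion (acid-promoted epoxide-opening cyclisation), which fixes the configuration of chromene C2.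

Step 14
Reactants: 23 (2S,3R)-2-{2-[(1R,2R,3R)-2-{[tert-butyl(dimethyl)silyl]oxy}-1,3-dimethylcyclohexyl]ethyl}-8-methoxy-5,6-bis(methoxymethoxy)-2-methyl-3,4-dihydro-2H-chromen-3-ol
Product: 24 tert-butyl{[(1R,2R,6R)-2-{2-[(2S)-8-methoxy-5,6-bis(methoxymethoxy)-2-methyl-2H-chromen-2-yl]ethyl}-2,6-dimethylcyclohexyl]oxy}dimethylsilane
Conditions: Martin sulfurane (Ph2S[OC(CF3)2Ph]2), CH2Cl2, 0 °C to rt
Reagents that add atoms: none
Why: Dehydration through the alkoxysulfonium ion (E2 elimination) can only remove a benzylic C4 hydrogen because C2 is quaternary, so the 2H-chromene should form without touching the C2 stereocentre.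

Step 15
Reactants: 24 tert-butyl{[(1R,2R,6R)-2-{2-[(2S)-8-methoxy-5,6-bis(methoxymethoxy)-2-methyl-2H-chromen-2-yl]ethyl}-2,6-dimethylcyclohexyl]oxy}dimethylsilane
Product: 25 (1R,2R,6R)-2-{2-[(2S)-8-methoxy-5,6-bis(methoxymethoxy)-2-methyl-2H-chromen-2-yl]ethyl}-2,6-dimethylcyclohexan-1-ol
Conditions: Bu4NF, THF, 60 °C
Reagents that add atoms: none
Why: Fluoride-mediated desilylation frees the hindered secondary carbinol, while the acetal ethers and the chromene are inert to these basic conditions.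

Step 16
Reactants: 25 (1R,2R,6R)-2-{2-[(2S)-8-methoxy-5,6-bis(methoxymethoxy)-2-methyl-2H-chromen-2-yl]ethyl}-2,6-dimethylcyclohexan-1-ol
Product: 26 (2R,6R)-2-{2-[(2S)-8-methoxy-5,6-bis(methoxymethoxy)-2-methyl-2H-chromen-2-yl]ethyl}-2,6-dimethylcyclohexan-1-one
Conditions: Dess–Martin periodinane, NaHCO3, CH2Cl2, rt
Reagents that add atoms: none
Why: Dess–Martin oxidation under buffered, non-basic conditions should give the ketone without epimerising the adjacent methyl-bearing centre C3′.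

Step 17
Reactants: 26 (2R,6R)-2-{2-[(2S)-8-methoxy-5,6-bis(methoxymethoxy)-2-methyl-2H-chromen-2-yl]ethyl}-2,6-dimethylcyclohexan-1-one
Product: 27 (2S)-2-{2-[(1R,3R)-1,3-dimethyl-2-methylidenecyclohexyl]ethyl}-8-methoxy-5,6-bis(methoxymethoxy)-2-methyl-2H-chromene
Conditions: Cp2Ti(μ-Cl)(μ-CH2)AlMe2 (Tebbe reagent), pyridine (cat.), THF/toluene, −40 °C to rt
Reagents that add atoms: Tebbe reagent, C[Al-]1(C)C[Ti](C2C=CC=C2)(C2C=CC=C2)[Cl+]1
Why: Titanium-mediated carbonyl methylenation (Tebbe olefination) is non-basic and tolerates a ketone flanked by a quaternary and a tertiary carbon, so the exocyclic alkene should form without enolisation at C3′.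

Step 18
Reactants: 27 (2S)-2-{2-[(1R,3R)-1,3-dimethyl-2-methylidenecyclohexyl]ethyl}-8-methoxy-5,6-bis(methoxymethoxy)-2-methyl-2H-chromene
Product: 29 (2S)-2-{2-[(1R,3R)-1,3-dimethyl-2-methylidenecyclohexyl]ethyl}-8-methoxy-2-methyl-2H-chromene-5,6-diol, via bis-silyl ether 28 (not isolated)
Conditions: Me3SiOTf, 2,2′-bipyridyl, CH2Cl2, 0 °C, argon; then H2O, rt
Reagents that add atoms: none
Why: Silyl triflate/bipyridyl cleavage of the aryl MOM acetals to aryl silyl ethers and their hydrolysis is a non-acidic deprotection, chosen so that the exocyclic alkene and the chromene never meet protic acid, with air excluded to protect the electron-rich catechol.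

**Compound list**

1 | (E)-2-methylbut-2-enal | C/C=C(\C)C=O | starting material
2 | (E)-tert-butyl(dimethyl)[(2-methylbuta-1,3-dien-1-yl)oxy]silane | C=C/C(C)=C/O[Si](C)(C)C(C)(C)C | intermediate
3 | 2-methylprop-2-enal (methacrolein) | CC(=C)C=O | starting material
4 | (1S,2R)-2-{[tert-butyl(dimethyl)silyl]oxy}-1,3-dimethylcyclohex-3-ene-1-carbaldehyde (OTBS cis to CHO) | CC(C)(C)[Si](C)(C)O[C@@H]1C(C)=CCC[C@]1(C)C=O | intermediate
5 | (1S,2R,3R)-2-{[tert-butyl(dimethyl)silyl]oxy}-1,3-dimethylcyclohexane-1-carbaldehyde | CC(C)(C)[Si](C)(C)O[C@@H]1[C@H](C)CCC[C@]1(C)C=O | intermediate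
6 | tert-butyl{[(1R,2R,6R)-2-ethenyl-2,6-dimethylcyclohexyl]oxy}dimethylsilane | CC(C)(C)[Si](C)(C)O[C@@H]1[C@H](C)CCC[C@]1(C)C=C | intermediate
7 | 4-methoxybenzene-1,2-diol | COc1ccc(O)c(O)c1 | starting material
8 | 4-methoxy-1,2-bis(methoxymethoxy)benzene | COCOc1ccc(OC)cc1OCOC | intermediate
9 | 1-bromo-2-methoxy-4,5-bis(methoxymethoxy)benzene | COCOc1cc(OC)c(Br)cc1OCOC | intermediate
10 | [2-methoxy-4,5-bis(methoxymethoxy)phenyl]lithium | COCOc1cc(OC)c([Li])cc1OCOC | intermediate (not isolated)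
11 | dimethyl [2-methoxy-4,5-bis(methoxymethoxy)phenyl]boronate | COCOc1cc(OC)c(B(OC)OC)cc1OCOC | intermediate (not isolated)
12 | 2-methoxy-4,5-bis(methoxymethoxy)phenol | COCOc1cc(OC)c(O)cc1OCOC | intermediate
13 | 2-[2-methoxy-4,5-bis(methoxymethoxy)phenoxy]oxane (racemic at the acetal carbon) | COCOc1cc(OC)c(OC2CCCCO2)cc1OCOC | intermediate
14 | 1-bromobut-2-yne | CC#CCBr | starting material
15 | [3-methoxy-5,6-bis(methoxymethoxy)-2-(oxan-2-yloxy)phenyl]lithium | [Li]c1c(OCOC)c(OCOC)cc(OC)c1OC1CCCCO1 | intermediate (not isolated)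
16 | 2-[2-(but-2-yn-1-yl)-6-methoxy-3,4-bis(methoxymethoxy)phenoxy]oxane | CC#CCc1c(OCOC)c(OCOC)cc(OC)c1OC1CCCCO1 | intermediate
17 | chlorobis(cyclopentadienyl){(2E)-4-[3-methoxy-5,6-bis(methoxymethoxy)-2-(oxan-2-yloxy)phenyl]but-2-en-2-yl}zirconium | C/C(=C\Cc1c(OCOC)c(OCOC)cc(OC)c1OC1CCCCO1)[Zr](Cl)(C1C=CC=C1)C1C=CC=C1 | intermediate (not isolated)
18 | 2-{2-[(2E)-3-iodobut-2-en-1-yl]-6-methoxy-3,4-bis(methoxymethoxy)phenoxy}oxane | I/C(C)=C/Cc1c(OCOC)c(OCOC)cc(OC)c1OC1CCCCO1 | intermediate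
19 | 9-{2-[(1S,2R,3R)-2-{[tert-butyl(dimethyl)silyl]oxy}-1,3-dimethylcyclohexyl]ethyl}-9-borabicyclo[3.3.1]nonane (same spatial arrangement as 6; descriptor at C1 changes by priority only) | CC(C)(C)[Si](C)(C)O[C@@H]1[C@H](C)CCC[C@]1(C)CCB2C3CCCC2CCC3 | intermediate (not isolated)
20 | 2-{2-[(2E)-5-[(1R,2R,3R)-2-{[tert-butyl(dimethyl)silyl]oxy}-1,3-dimethylcyclohexyl]-3-methylpent-2-en-1-yl]-6-methoxy-3,4-bis(methoxymethoxy)phenoxy}oxane (both epimers at the oxane acetal carbon) | CC(C)(C)[Si](C)(C)O[C@@H]1[C@H](C)CCC[C@]1(C)CC/C(C)=C/Cc2c(OCOC)c(OCOC)cc(OC)c2OC3CCCCO3 | intermediate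
21 | 2-{2-{[(2R,3R)-3-{2-[(1R,2R,3R)-2-{[tert-butyl(dimethyl)silyl]oxy}-1,3-dimethylcyclohexyl]ethyl}-3-methyloxiran-2-yl]methyl}-6-methoxy-3,4-bis(methoxymethoxy)phenoxy}oxane (both epimers at the oxane acetal carbon) | CC(C)(C)[Si](C)(C)O[C@@H]1[C@H](C)CCC[C@]1(C)CC[C@@]2(C)O[C@@H]2Cc3c(OCOC)c(OCOC)cc(OC)c3OC4CCCCO4 | intermediate
22 | 2-{[(2R,3R)-3-{2-[(1R,2R,3R)-2-{[tert-butyl(dimethyl)silyl]oxy}-1,3-dimethylcyclohexyl]ethyl}-3-methyloxiran-2-yl]methyl}-6-methoxy-3,4-bis(methoxymethoxy)phenol | CC(C)(C)[Si](C)(C)O[C@@H]1[C@H](C)CCC[C@]1(C)CC[C@@]2(C)O[C@@H]2Cc3c(OCOC)c(OCOC)cc(OC)c3O | intermediate (not isolated)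
23 | (2S,3R)-2-{2-[(1R,2R,3R)-2-{[tert-butyl(dimethyl)silyl]oxy}-1,3-dimethylcyclohexyl]ethyl}-8-methoxy-5,6-bis(methoxymethoxy)-2-methyl-3,4-dihydro-2H-chromen-3-ol | CC(C)(C)[Si](C)(C)O[C@@H]1[C@H](C)CCC[C@]1(C)CC[C@@]2(C)[C@H](O)Cc3c(OCOC)c(OCOC)cc(OC)c3O2 | intermediate
24 | tert-butyl{[(1R,2R,6R)-2-{2-[(2S)-8-methoxy-5,6-bis(methoxymethoxy)-2-methyl-2H-chromen-2-yl]ethyl}-2,6-dimethylcyclohexyl]oxy}dimethylsilane | CC(C)(C)[Si](C)(C)O[C@@H]1[C@H](C)CCC[C@]1(C)CC[C@@]2(C)C=Cc3c(OCOC)c(OCOC)cc(OC)c3O2 | intermediate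
25 | (1R,2R,6R)-2-{2-[(2S)-8-methoxy-5,6-bis(methoxymethoxy)-2-methyl-2H-chromen-2-yl]ethyl}-2,6-dimethylcyclohexan-1-ol | O[C@@H]1[C@H](C)CCC[C@]1(C)CC[C@@]2(C)C=Cc3c(OCOC)c(OCOC)cc(OC)c3O2 | intermediate
26 | (2R,6R)-2-{2-[(2S)-8-methoxy-5,6-bis(methoxymethoxy)-2-methyl-2H-chromen-2-yl]ethyl}-2,6-dimethylcyclohexan-1-one | O=C1[C@H](C)CCC[C@]1(C)CC[C@@]2(C)C=Cc3c(OCOC)c(OCOC)cc(OC)c3O2 | intermediate
27 | (2S)-2-{2-[(1R,3R)-1,3-dimethyl-2-methylidenecyclohexyl]ethyl}-8-methoxy-5,6-bis(methoxymethoxy)-2-methyl-2H-chromene | C=C1[C@H](C)CCC[C@]1(C)CC[C@@]2(C)C=Cc3c(OCOC)c(OCOC)cc(OC)c3O2 | intermediate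
28 | (2S)-2-{2-[(1R,3R)-1,3-dimethyl-2-methylidenecyclohexyl]ethyl}-8-methoxy-2-methyl-5,6-bis[(trimethylsilyl)oxy]-2H-chromene | C=C1[C@H](C)CCC[C@]1(C)CC[C@@]2(C)C=Cc3c(O[Si](C)(C)C)c(O[Si](C)(C)C)cc(OC)c3O2 | intermediate (not isolated)
29 | (2S)-2-{2-[(1R,3R)-1,3-dimethyl-2-methylidenecyclohexyl]ethyl}-8-methoxy-2-methyl-2H-chromene-5,6-diol | C=C1[C@H](C)CCC[C@]1(C)CC[C@@]1(C)C=Cc2c(O)c(O)cc(OC)c2O1 | target

**Count and risks**

Total step count: 18. Longest linear sequence: 14 steps (steps 5–18, from 4-methoxybenzene-1,2-diol); the cyclohexane branch from 1 runs through 12 steps (steps 1–4 and 11–18).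

Steps most likely to fail:

Step 2. What may go wrong: the silyl dienol ether may be consumed by protodesilylation or by Mukaiyama-type addition under the strongly acidic catalyst, or the catalyst may discriminate poorly between the two enal faces or between endo and exo approach. Fallback (resolution in place of asymmetric catalysis), setting out from 2 and 3: the cycloaddition is run with Me2AlCl in CH2Cl2 at −78 °C, which should give the racemic cis adduct, that is 4 together with its enantiomer (1R,2S)-2-{[tert-butyl(dimethyl)silyl]oxy}-1,3-dimethylcyclohex-3-ene-1-carbaldehyde F1. Condensation of the mixture with (1R,2R)-N,N′-dimethyl-1,2-diphenylethane-1,2-diamine (molecular sieves, Et2O) gives two diastereomeric aminals, the imidazolidine of 4 F2 and the imidazolidine of the enantiomer F3, which are separated by chromatography. Mild hydrolysis of F2 (aqueous AcOH, THF) returns to the route at 4.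

Step 3. What may go wrong: the two alkene faces may be discriminated poorly on the metal surface, or the double bond may migrate toward the silyloxy carbon with loss of the C2′/C3′ relay. Fallback (a temporary cis-fused ring enforces the face), setting out from 4: NaBH4 (MeOH, 0 °C) gives [(1R,2R)-2-{[tert-butyl(dimethyl)silyl]oxy}-1,3-dimethylcyclohex-3-en-1-yl]methanol F4, and Bu4NF gives the cis-diol (1R,6R)-6-(hydroxymethyl)-2,6-dimethylcyclohex-2-en-1-ol F5. 2,2-Dimethoxypropane with PPTS closes the acetonide (4aR,8aR)-2,2,4a,8-tetramethyl-4a,5,6,8a-tetrahydro-4H-1,3-benzodioxine F6, whose dioxane ring covers the face that carried both oxygen substituents. Hydrogenation (H2, Pd/C, EtOAc) from the open convex face should give (4aR,8R,8aR)-2,2,4a,8-tetramethylhexahydro-4H-1,3-benzodioxine F7. Aqueous AcOH releases (1R,2R,6R)-2-(hydroxymethyl)-2,6-dimethylcyclohexan-1-ol F8, TEMPO/PhI(OAc)2 oxidises only the primary alcohol to (1S,2R,3R)-2-hydroxy-1,3-dimethylcyclohexane-1-carbaldehyde F9, and TBSOTf/2,6-lutidine returns to the route at 5.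

Step 13. What may go wrong: the phenol may attack the secondary epoxide carbon (5-exo closure to a dihydrobenzofuran), the epoxide may be solvolysed before the phenol is free, or partial ionisation at the tertiary carbon may erode the C2 configuration. Fallback (a catalytically generated thiiranium ion replaces the epoxide and bypasses steps 12–14), setting out from 20: PPTS in MeOH gives 2-[(2E)-5-[(1R,2R,3R)-2-{[tert-butyl(dimethyl)silyl]oxy}-1,3-dimethylcyclohexyl]-3-methylpent-2-en-1-yl]-6-methoxy-3,4-bis(methoxymethoxy)phenol F10. Lewis-base-catalysed enantioselective sulfenoetherification (N-(phenylsulfanyl)succinimide, BINAM-derived selenophosphoramide catalyst of the appropriate hand, MsOH, CH2Cl2, −20 °C) should close the pyran ring 6-endo by anti addition of sulfur and phenol oxygen, giving tert-butyl{[(1R,2R,6R)-2-{2-[(2S,3R)-8-methoxy-5,6-bis(methoxymethoxy)-2-methyl-3-(phenylsulfanyl)-3,4-dihydro-2H-chromen-2-yl]ethyl}-2,6-dimethylcyclohexyl]oxy}dimethylsilane F11. mCPBA at −78 °C gives the corresponding sulfoxide F12, and thermal syn-elimination (toluene, 100 °C, NaHCO3) toward the benzylic hydrogen returns to the route at 24.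

Further compounds
F1 | step 2 | (1R,2S)-2-{[tert-butyl(dimethyl)silyl]oxy}-1,3-dimethylcyclohex-3-ene-1-carbaldehyde (enantiomer of 4) | CC(C)(C)[Si](C)(C)O[C@H]1C(C)=CCC[C@@]1(C)C=O
F2 | step 2 | (4R,5R)-2-[(1R,2R)-2-{[tert-butyl(dimethyl)silyl]oxy}-1,3-dimethylcyclohex-3-en-1-yl]-1,3-dimethyl-4,5-diphenylimidazolidine (aminal of 4) | CC(C)(C)[Si](C)(C)O[C@@H]1C(C)=CCC[C@]1(C)C2N(C)[C@H](c3ccccc3)[C@@H](c3ccccc3)N2C
F3 | step 2 | (4R,5R)-2-[(1S,2S)-2-{[tert-butyl(dimethyl)silyl]oxy}-1,3-dimethylcyclohex-3-en-1-yl]-1,3-dimethyl-4,5-diphenylimidazolidine (aminal of F1) | CC(C)(C)[Si](C)(C)O[C@H]1C(C)=CCC[C@@]1(C)C2N(C)[C@H](c3ccccc3)[C@@H](c3ccccc3)N2C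
F4 | step 3 | [(1R,2R)-2-{[tert-butyl(dimethyl)silyl]oxy}-1,3-dimethylcyclohex-3-en-1-yl]methanol | CC(C)(C)[Si](C)(C)O[C@@H]1C(C)=CCC[C@]1(C)CO
F5 | step 3 | (1R,6R)-6-(hydroxymethyl)-2,6-dimethylcyclohex-2-en-1-ol | O[C@@H]1C(C)=CCC[C@]1(C)CO
F6 | step 3 | (4aR,8aR)-2,2,4a,8-tetramethyl-4a,5,6,8a-tetrahydro-4H-1,3-benzodioxine | O1[C@@H]2C(C)=CCC[C@]2(C)COC1(C)C
F7 | step 3 | (4aR,8R,8aR)-2,2,4a,8-tetramethylhexahydro-4H-1,3-benzodioxine | O1[C@@H]2[C@H](C)CCC[C@]2(C)COC1(C)C
F8 | step 3 | (1R,2R,6R)-2-(hydroxymethyl)-2,6-dimethylcyclohexan-1-ol | O[C@@H]1[C@H](C)CCC[C@]1(C)CO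
F9 | step 3 | (1S,2R,3R)-2-hydroxy-1,3-dimethylcyclohexane-1-carbaldehyde | O[C@@H]1[C@H](C)CCC[C@]1(C)C=O
F10 | step 13 | 2-[(2E)-5-[(1R,2R,3R)-2-{[tert-butyl(dimethyl)silyl]oxy}-1,3-dimethylcyclohexyl]-3-methylpent-2-en-1-yl]-6-methoxy-3,4-bis(methoxymethoxy)phenol | CC(C)(C)[Si](C)(C)O[C@@H]1[C@H](C)CCC[C@]1(C)CC/C(C)=C/Cc2c(OCOC)c(OCOC)cc(OC)c2O
F11 | step 13 | tert-butyl{[(1R,2R,6R)-2-{2-[(2S,3R)-8-methoxy-5,6-bis(methoxymethoxy)-2-methyl-3-(phenylsulfanyl)-3,4-dihydro-2H-chromen-2-yl]ethyl}-2,6-dimethylcyclohexyl]oxy}dimethylsilane | CC(C)(C)[Si](C)(C)O[C@@H]1[C@H](C)CCC[C@]1(C)CC[C@@]2(C)[C@H](Sc4ccccc4)Cc3c(OCOC)c(OCOC)cc(OC)c3O2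
F12 | step 13 | S-oxide of F11 (3-(benzenesulfinyl)chroman, both configurations at sulfur) | CC(C)(C)[Si](C)(C)O[C@@H]1[C@H](C)CCC[C@]1(C)CC[C@@]2(C)[C@H](S(=O)c4ccccc4)Cc3c(OCOC)c(OCOC)cc(OC)c3O2
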